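All runs stem from a simulated flask on assumed constants, and the scatter is random.

**The first decision.** Decide first which clock to read, and read the solid's. These are the flasks, the readings and the questions:

the same everywhere: solid substrate 0.20 M
- Wednesday's: partner 0.30 M; run made earlier
- Thursday's: partner 0.45 M; run made earlier
- flask: partner 0.600 M; time 3.0 d

- Wednesday's (time / d: first product / %, solid substrate / %): 0.208: 11.0, 77.0; 0.417: 27.3, 59.3; 1.04: 69.9, 9.2; 2.50: 90.9, 0.9
- Thursday's (time / d: first product / %, solid substrate / %): 0.208: 14.0, 76.3; 0.417: 32.4, 56.3; 1.04: 83.8, 0; 2.50: 83.1, 0

(standard deviation of a reading: 0.5 percentage points)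

- at the start none of the solid substrate is in solution
- a reading or a percentage of first product counts all its forms, free or not

- equivalents of partner to solid substrate, everything else as given, that leave most first product at 3.0 d
- the amount of first product then, in percent of the solid substrate charged
- the amount of first product with the amounts as given

**The early slope.** In Thursday's run 43.7% of the solid had gone by 0.417 d, a dissolving rate of 0.210 M d⁻¹. The charge divided by that rate gives 0.954 d, the clearing time: how long the solid lasts on its early straight fall. Wednesday's readings give 1.02 d. A factor of 1.50 in [partner] shifts this clock by a factor of 1.07, so dissolving reads as the rate-limiting step until then.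

**The curve drawn.** Now draw the flask at 0.600 M on Thursday's clock. First product starts behind the solid: in Thursday's run, 14.0% had formed at 0.208 d, when 23.7% of the solid had gone. The curve then bends near 0.954 d, and 2.05 d remain after that. For the level, the readings at 2.50 d dropped from 90.9% to 83.1% between the two partner charges. One more equal step in partner gives 75.3%, my own figure.

**The forecast.** The forecast gives 77%, above my figure, and a best of 92.5% at 1.27 equiv. It reads Thursday's flat end to mean “first product isn't consumed afterwards”.

**The result.** The flask gives 70.7%, 6.3 percentage points below the forecast, and a best of 92.1% at 1.29 equiv.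

    starting material + partner → first product (k = 3.00 × 10⁻⁴ L mol⁻¹ s⁻¹)
    partner + first product → double product (k = 6.00 × 10⁻⁶ L mol⁻¹ s⁻¹)
    partner + double product → tris adduct (k = 9.60 × 10⁻⁶ L mol⁻¹ s⁻¹)
    solid substrate ⇌ starting material, rate k4*(cs4 - [starting material]) while solid is left; crystals form when [starting material] > cs4 (solubility = 0.0760 M, k = 4.00 × 10⁻⁵ s⁻¹)
    crystals ⇌ first product, rate k5*(cs5 - [first product]) while solid is left; crystals form when [first product] > cs5 (solubility = 0.110 M, k = 1.60 × 10⁻⁴ s⁻¹)

**The clock reused.** The straight fall predicts 68.6% solid in the flask at 0.300 d, and it holds 66.7%. Past clearing, first product falls from 85.2% at 1.50 d to 70.7% at 3.00 d. For the neighbouring flask with 0.50 M of solid substrate and 1.20 equiv of partner, the straight fall extended reads 2.39 d, but that is just the early slope carried on, and it was read at 2.25 equiv in Thursday's run. At 3.00 d that neighbouring flask holds solid substrate 0%, starting material 5.35%, partner 11.9% of its own charge, first product 85.8% and tris adduct 2.20%.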